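The readings were computed on assumed constants; the scatter is artificial.

If you see these flasks only as a J peak growing, ask of each one not how much J is made but what fraction of its ceiling is still missing at the end.

| flask | D | G | temperature | remark | time |
|---|---|---|---|---|---|
| Monday's | 24 mM | 1.5 equiv | 2 °C | run made earlier |  |
| Tuesday's | 24 mM | 2.4 equiv | 52 °C | run made earlier |  |
| Sunday's | 36 mM | 1.1 equiv | 2 °C | run made earlier |  |
| violet | 24 mM | 1.10 equiv | 70 °C |  | 3.0 min |
| teal | 24 mM | 1.10 equiv | 40 °C |  | 3.0 min |
| red | 24 mM | 1.10 equiv | −20 °C |  | 3.0 min |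
| blue | 24 mM | 1.10 equiv | 10 °C |  | 3.0 min |

- Monday's (time / min: J / %): 12.0: 2.6; 25.0: 5.8; 40.0: 7.3; 60.0: 10.6; 80.0: 13.0
- Tuesday's (time / min: J / %): 0.667: 39.4; 0.833: 46.3; 1.33: 59.5; 2.00: 66.3; 3.00: 69.8; 5.00: 69.8; 8.00: 68.8
- Sunday's (time / min: J / %): 8.00: 1.1; 12.0: 2.3; 25.0: 3.2; 40.0: 6.4; 80.0: 10.6

(readings scatter by 0.5 percentage points)

- the flask that comes out highest in amount of J, in percent of the D charged, or "all alike" when all lie within 1.5 percentage points (violet / teal / red / blue / all alike)
- J at the end, in percent of the D charged, violet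
- J at the end, in percent of the D charged, teal
- J at the end, in percent of the D charged, red
- J at the end, in percent of the D charged, blue

- a species is counted by the D in it: one Z counts as two
- steps under discussion: D + G -> E; E <-> J; D + E -> Z; G -> X

How fast does that fraction left shrink? Take Tuesday's 69.8 % at 3.00 min as the ceiling. The fraction left is then 0.436 at 0.667 min and 0.148 at 1.33 min, so between those two readings it shrinks as exp(−rt), with an approach rate r of 1.63 min⁻¹. Run back to the start, that line gives 1.29 and not the whole charge of the gap, so the decay sets in after a lag; r is a rate of the tail, and I neglect the lag in what follows.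

How does r move with temperature? Against the same ceiling, Monday's last reading leaves 0.814 after 80.0 min, so r at 2 °C is 0.00258 min⁻¹, slower than Tuesday's by a factor of 632. I set the difference in G aside and take from these two runs the approach energy, the apparent activation energy that carries r from one temperature to another: 96.0 kJ mol⁻¹.

What is left at 3.0 min? Teal has r = 0.419 min⁻¹ and keeps a fraction 0.285. Blue keeps 0.975, and red keeps 1.00. Violet has r = 10.5 min⁻¹, which gives 45.4 halvings, so its fraction left is negligible.

How high is the ceiling? The readings show no plateau at 1.10 equiv, since Monday's and Sunday's are still rising at their last readings, so I keep Tuesday's 69.8 %, read at 2.4 equiv, and that difference in G stays an open risk in the numbers below. My reckoning is then 69.8 % for violet, 49.9 % for teal, 1.74 % for blue and 0.0141 % for red, with violet highest.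

The forecast differs in its numbers but not its winner, “Violet should be highest”: 60 % for violet, 27 % for teal, 0.03 % for red and 1.3 % for blue.

The flasks give 53.9 % in violet, 32.4 % in teal, 0 % in red and 0.800 % in blue, so violet is highest.

    D + G → E (k = 3.50 M⁻¹ s⁻¹, Ea = 38.0 kJ mol⁻¹)
    E ⇌ J (K = 7.90, k = 0.170 s⁻¹, Ea = 93.0 kJ mol⁻¹, ΔH = −53.0 kJ mol⁻¹)
    D + E → Z (k = 4.10 M⁻¹ s⁻¹, Ea = 46.0 kJ mol⁻¹)
    G → X (k = 0.00400 s⁻¹, Ea = 87.0 kJ mol⁻¹)
    (constants at 70 °C)

Violet's J has come to rest: ten times the time leaves it at 53.9 %, while G falls from 10.7 % to 0.0159 % of its charge and X rises from 4.34 mM to 7.10 mM. Teal has not: measured against its 50.7 % at 30.0 min, its fraction left at 3.0 min is 0.361, where I reckoned 0.285. Blue is further off: the approach energy of 96.0 kJ mol⁻¹ and my ceiling put it at 15.6 % at 30.0 min. Blue's J climbs from 0.800 % to 12.5 %.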